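**Retrosynthetic overview**

1. The last bond made is the side-chain ester, by acylation of alkannin with 3-methylbut-2-enoic acid. Alkannin comes from a 5,8-dimethoxy-1-naphthol by para-oxidation (oxygen at C1) and cleavage of the two peri methyl ethers.
2. Key disconnection: quinone ring A (C1–C2–C3–C4–C4a–C8a, C2 carrying the side chain) is cut at C2=C3 and at C1–C8a. This is a [4+2] C–H annulation of an aroyl sulfoxonium ylide (C4a, C8a–H, C4=O, ylide carbon C3) with a terminal alkyne (C1–H, C2) that already holds the complete (S)-side chain as its silyl ether.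
3. Enabling feature: in ring A, C4 is a carbonyl carbon bound to ring B and its neighbour C3 carries only H, so C4/C3 can act as directing acyl group and carbene carbon. C8a is the single free ortho C–H of ring B because the other ortho position (C5) carries oxygen. C1 has no carbon substituent, so a terminal alkyne suffices and its oxygen can be added afterwards, para to the C4 hydroxyl.
4. The stereocenter is set earlier by asymmetric transfer hydrogenation of an alkynyl ketone. During the annulation it sits at a propargylic, non-enolisable position.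
5. Ring order: ring B is bought (methyl 2,5-dimethoxybenzoate); ring A is the only ring made, in step 7.

Key step: step 7

Remark: atom numbers C1–C8a are those of the naphthoquinone core of the target (ring A = quinone ring, ring B = dihydroxybenzene ring); 4-methylpent-3-enoic acid, ethynyltrimethylsilane, methyl 2,5-dimethoxybenzoate and 3-methylbut-2-enoic acid are taken as purchasable.

**Route**

Step 1
Reactants: 1 4-methylpent-3-enoic acid
Product: 2 N-methoxy-N,4-dimethylpent-3-enamide
Conditions: MeNHOMe·HCl, EDC·HCl, N-methylmorpholine, CH2Cl2, 0 °C to rt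
Reagents that add atoms: N,O-dimethylhydroxylamine hydrochloride, CNOC.Cl
Why: Carbodiimide-mediated amide coupling (Weinreb amide formation) of an unhindered acid is routine, and the mild base should leave the β,γ-double bond out of conjugation.

Step 2
Reactants: 2 N-methoxy-N,4-dimethylpent-3-enamide; 3 ethynyltrimethylsilane
Product: 6 6-methyl-1-(trimethylsilyl)hept-5-en-1-yn-3-one, via lithium (trimethylsilyl)acetylide 4 (not isolated), via lithium hemiaminal alkoxide 5 (not isolated)
Conditions: 3, n-BuLi, THF, −78 °C; then 2, −78 to 0 °C; cold 1 M HCl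
Reagents that add atoms: none
Why: Weinreb ketone synthesis, in which the lithium acetylide adds only once because the N-methoxy-chelated tetrahedral adduct persists until the acidic quench, so the ynone should form without over-addition.

Step 3
Reactants: 6 6-methyl-1-(trimethylsilyl)hept-5-en-1-yn-3-one
Product: 7 (3S)-6-methyl-1-(trimethylsilyl)hept-5-en-1-yn-3-ol
Conditions: Ru[(S,S)-TsNCHPhCHPhNH](η6-p-cymene) (0.5 mol %, preformed amido complex), i-PrOH, rt
Reagents that add atoms: none
Why: Noyori asymmetric transfer hydrogenation of an alkynyl ketone, in which the (S,S)-diamine ruthenium hydride distinguishes the alkynyl from the alkyl substituent and should deliver hydride to the face that gives the (S)-propargylic alcohol, while the base-free preformed catalyst should spare the acidic methylene group between carbonyl and alkene.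

Step 4
Reactants: 7 (3S)-6-methyl-1-(trimethylsilyl)hept-5-en-1-yn-3-ol
Product: 8 tert-butyldimethyl{[(3S)-6-methyl-1-(trimethylsilyl)hept-5-en-1-yn-3-yl]oxy}silane
Conditions: TBSCl, imidazole, DMF, 0 °C to rt
Reagents that add atoms: tert-butyldimethylsilyl chloride (TBSCl), CC(C)(C)[Si](C)(C)Cl
Why: Standard silylation of a secondary alcohol, which turns the propargylic oxygen into a poor leaving group for the later organorhodium steps and does not touch the C–O bond of the stereocenter.

Step 5
Reactants: 8 tert-butyldimethyl{[(3S)-6-methyl-1-(trimethylsilyl)hept-5-en-1-yn-3-yl]oxy}silane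
Product: 9 tert-butyldimethyl{[(3S)-6-methylhept-5-en-1-yn-3-yl]oxy}silane
Conditions: K2CO3 (cat.), MeOH, rt
Reagents that add atoms: none
Why: Base-catalysed methanolysis of the alkynyl C–Si bond (protodesilylation) is selective for the alkynylsilane over the alkyl TBS ether and should free the terminal alkyne.

Step 6
Reactants: 10 methyl 2,5-dimethoxybenzoate
Product: 11 dimethylsulfoxonium 2-(2,5-dimethoxyphenyl)-2-oxoethylide
Conditions: Me3S(O)I, KOtBu, THF, reflux; then 10, reflux
Reagents that add atoms: trimethylsulfoxonium iodide, C[S+](C)(C)=O.[I-]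
Why: Corey–Chaykovsky-type acylation of dimethylsulfoxonium methylide by an ester, in which the ylide carbon attacks the ester carbonyl, methoxide leaves and deprotonates the β-keto sulfoxonium salt to the stabilised ylide, which should not react a second time.

Step 7
Reactants: 11 dimethylsulfoxonium 2-(2,5-dimethoxyphenyl)-2-oxoethylide; 9 tert-butyldimethyl{[(3S)-6-methylhept-5-en-1-yn-3-yl]oxy}silane
Product: 13 3-[(1S)-1-(tert-butyldimethylsilyloxy)-4-methylpent-3-en-1-yl]-5,8-dimethoxynaphthalen-1-ol, via naphthalen-1(2H)-one keto tautomer 12 (not isolated)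
Conditions: [Cp*Rh(MeCN)3](SbF6)2 (5 mol %), NaOAc (20 mol %), ClCH2CH2Cl, 80 °C, Ar, 9 (1.5 equiv) added over 4 h
Reagents that add atoms: none
Why: The cationic Cp*Rh catalyst (trivalent rhodium), held by the ylide carbonyl, should cleave the only free ortho C–H bond (C8a–H) by acetate-assisted concerted metalation–deprotonation, the terminal alkyne should then insert into the aryl–Rh bond (C8a–C1 formed), the ylide carbon C3 should bind rhodium and lose DMSO to give a rhodium carbene, the alkenyl carbon C2 should migrate onto this carbene (C2–C3 formed), and protonation should release the keto tautomer 12, which enolises to naphthol 13. The closest known reaction type is the trivalent-rhodium-catalysed C–H activation and [4+2] annulation of aroyl sulfoxonium ylides with alkynes to 1-naphthols. Ring A is the one ring closed, as a six-membered carbocycle by formal [4+2] annulation, the closing event being the 1,1-migratory insertion of C2 into the carbene at C3 within a seven-membered rhodacycle. No stereocenter is formed, and the propargylic stereocenter should pass unchanged because the medium is neutral and its C–O bond is a silyl ether that is slow to undergo β-oxygen elimination from the alkenyl-rhodium intermediate. The step needs site selectivity, secured because the other ortho position of the arene carries the C5 methoxy group, and regioselectivity of insertion (aryl to the terminal CH, rhodium to the substituted carbon), secured by the bulk of the branched propargylic substituent, by coordination of its ether oxygen to rhodium and by the peri methoxy group at C8, next to which only H at C1 fits. Slow addition of the alkyne should limit its oligomerisation, and because DMSO is the internal leaving group no external oxidant is present that could attack the prenyl double bond.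

Step 8
Reactants: 13 3-[(1S)-1-(tert-butyldimethylsilyloxy)-4-methylpent-3-en-1-yl]-5,8-dimethoxynaphthalen-1-ol
Product: 14 2-[(1S)-1-(tert-butyldimethylsilyloxy)-4-methylpent-3-en-1-yl]-5,8-dimethoxynaphthalene-1,4-dione
Conditions: ON(SO3K)2 (2.5 equiv), aq. KH2PO4, acetone, 0 °C to rt
Reagents that add atoms: potassium nitrosodisulfonate ON(SO3K)2, [K+].[K+].[O]N(S(=O)(=O)[O-])S(=O)(=O)[O-]
Why: Teuber oxidation, in which one nitrosodisulfonate radical abstracts the phenolic hydrogen and a second couples at the free para position C1 (highest spin density) before the adduct collapses to the para-quinone, while the aryl methyl ethers, the silyl ether and the trisubstituted alkene should not react with this mild one-electron oxidant.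

Step 9
Reactants: 14 2-[(1S)-1-(tert-butyldimethylsilyloxy)-4-methylpent-3-en-1-yl]-5,8-dimethoxynaphthalene-1,4-dione
Product: 16 2-[(1S)-1-(tert-butyldimethylsilyloxy)-4-methylpent-3-en-1-yl]-5,8-dihydroxynaphthalene-1,4-dione, via bis(dichloroboryl) chelate 15 (not isolated)
Conditions: BCl3 (4 equiv), CH2Cl2, −78 to −30 °C; then H2O
Reagents that add atoms: none
Why: Chelation-controlled ether cleavage, in which BCl3 binds each quinone carbonyl together with its peri methoxy oxygen and chloride removes the methyl group as chloromethane, so that at low temperature only these two activated ethers should be cleaved while the secondary silyl ether and the alkene are left and the boron chelate is hydrolysed on work-up.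

Step 10
Reactants: 16 2-[(1S)-1-(tert-butyldimethylsilyloxy)-4-methylpent-3-en-1-yl]-5,8-dihydroxynaphthalene-1,4-dione
Product: 17 alkannin, 5,8-dihydroxy-2-[(1S)-1-hydroxy-4-methylpent-3-en-1-yl]naphthalene-1,4-dione
Conditions: HF·pyridine, pyridine, THF, 0 °C to rt
Reagents that add atoms: none
Why: Fluoride-mediated desilylation under buffered, non-basic conditions cleaves only the Si–O bond, so the acidic naphthazarin core and the configuration of the stereocenter (C–O bond untouched) should be unaffected.

Step 11
Reactants: 17 alkannin; 18 3-methylbut-2-enoic acid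
Product: 19 alkannin β,β-dimethylacrylate, (1S)-1-(5,8-dihydroxy-1,4-dioxo-1,4-dihydronaphthalen-2-yl)-4-methylpent-3-en-1-yl 3-methylbut-2-enoate
Conditions: DCC (1.2 equiv), DMAP (10 mol %), CH2Cl2, 0 °C to rt
Reagents that add atoms: none
Why: Steglich esterification, in which the acid is activated as O-acylisourea and N-acylpyridinium ion and should acylate only the secondary side-chain alcohol, because both phenolic hydroxyls are tied up in strong hydrogen bonds to the quinone carbonyls, with retention at the stereocenter since its C–O bond is not broken.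

**Compound list**

1 | 4-methylpent-3-enoic acid | CC(C)=CCC(=O)O | starting material
2 | N-methoxy-N,4-dimethylpent-3-enamide | CC(C)=CCC(=O)N(C)OC | intermediate
3 | ethynyltrimethylsilane | C#C[Si](C)(C)C | starting material
4 | lithium (trimethylsilyl)acetylide | [Li+].[C-]#C[Si](C)(C)C | intermediate
5 | lithium 3-[methoxy(methyl)amino]-6-methyl-1-(trimethylsilyl)hept-5-en-1-yn-3-olate | CC(C)=CCC([O-])(C#C[Si](C)(C)C)N(C)OC.[Li+] | intermediate
6 | 6-methyl-1-(trimethylsilyl)hept-5-en-1-yn-3-one | CC(C)=CCC(=O)C#C[Si](C)(C)C | intermediate
7 | (3S)-6-methyl-1-(trimethylsilyl)hept-5-en-1-yn-3-ol | CC(C)=CC[C@H](O)C#C[Si](C)(C)C | intermediate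
8 | tert-butyldimethyl{[(3S)-6-methyl-1-(trimethylsilyl)hept-5-en-1-yn-3-yl]oxy}silane | CC(C)=CC[C@H](O[Si](C)(C)C(C)(C)C)C#C[Si](C)(C)C | intermediate
9 | tert-butyldimethyl{[(3S)-6-methylhept-5-en-1-yn-3-yl]oxy}silane | CC(C)=CC[C@H](O[Si](C)(C)C(C)(C)C)C#C | intermediate
10 | methyl 2,5-dimethoxybenzoate | COC(=O)c1cc(OC)ccc1OC | starting material
11 | dimethylsulfoxonium 2-(2,5-dimethoxyphenyl)-2-oxoethylide | COc1ccc(OC)c(c1)C(=O)C=S(C)(C)=O | intermediate
12 | 3-[(1S)-1-(tert-butyldimethylsilyloxy)-4-methylpent-3-en-1-yl]-5,8-dimethoxynaphthalen-1(2H)-one | CC(C)=CC[C@H](O[Si](C)(C)C(C)(C)C)C1=Cc2c(OC)ccc(OC)c2C(=O)C1 | intermediate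
13 | 3-[(1S)-1-(tert-butyldimethylsilyloxy)-4-methylpent-3-en-1-yl]-5,8-dimethoxynaphthalen-1-ol | CC(C)=CC[C@H](O[Si](C)(C)C(C)(C)C)c1cc(O)c2c(OC)ccc(OC)c2c1 | intermediate
14 | 2-[(1S)-1-(tert-butyldimethylsilyloxy)-4-methylpent-3-en-1-yl]-5,8-dimethoxynaphthalene-1,4-dione | CC(C)=CC[C@H](O[Si](C)(C)C(C)(C)C)C1=CC(=O)c2c(OC)ccc(OC)c2C1=O | intermediate
15 | 2-[(1S)-1-(tert-butyldimethylsilyloxy)-4-methylpent-3-en-1-yl]-5,8-bis[(dichloroboranyl)oxy]naphthalene-1,4-dione | CC(C)=CC[C@H](O[Si](C)(C)C(C)(C)C)C1=CC(=O)c2c(OB(Cl)Cl)ccc(OB(Cl)Cl)c2C1=O | intermediate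
16 | 2-[(1S)-1-(tert-butyldimethylsilyloxy)-4-methylpent-3-en-1-yl]-5,8-dihydroxynaphthalene-1,4-dione | CC(C)=CC[C@H](O[Si](C)(C)C(C)(C)C)C1=CC(=O)c2c(O)ccc(O)c2C1=O | intermediate
17 | alkannin, 5,8-dihydroxy-2-[(1S)-1-hydroxy-4-methylpent-3-en-1-yl]naphthalene-1,4-dione | CC(C)=CC[C@H](O)C1=CC(=O)c2c(O)ccc(O)c2C1=O | intermediate
18 | 3-methylbut-2-enoic acid | CC(C)=CC(=O)O | starting material
19 | alkannin β,β-dimethylacrylate | CC(C)=CC[C@H](OC(=O)C=C(C)C)C1=CC(=O)c2c(O)ccc(O)c2C1=O | target

**Step count and risks**

Total step count: 11. Longest linear sequence: 10 steps (steps 1–5, then 7–11).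

Steps most likely to fail:

1. Step 7. The terminal alkyne may be consumed by oligomerisation at its own C–H bond, the alkenyl-rhodium intermediate may undergo β-oxygen elimination, and C–H cleavage at the ortho position flanked by a methoxy group may be slow. Fallback (Dötz benzannulation; sets out from 9 and returns at 14, so steps 7 and 8 are both bypassed): 2-bromo-1,4-dimethoxybenzene is lithiated (n-BuLi, THF, −78 °C), added to Cr(CO)6 and O-methylated with Me3OBF4 to give the carbene complex pentacarbonyl[(2,5-dimethoxyphenyl)(methoxy)methylidene]chromium F1. Heating F1 with 9 in THF at 55 °C should give, by alkyne insertion, CO insertion and electrocyclisation, 2-[(1S)-1-(tert-butyldimethylsilyloxy)-4-methylpent-3-en-1-yl]-4,5,8-trimethoxynaphthalen-1-ol F2, with the larger alkyne substituent next to the new phenol carbon. Oxidation of crude F2 with (NH4)2Ce(NO3)6 in MeCN/H2O at 0 °C should remove the chromium fragment and convert the para-methoxynaphthol into quinone 14.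

2. Step 9. The Lewis acid may cleave the side-chain silyl ether or ionise the benzylic C–O bond, or the second methyl ether may be cleaved incompletely. Fallback (oxidative instead of Lewis-acidic demethylation; sets out from 14 and returns at 16): brief treatment of 14 with AgO and 6 M HNO3 in dioxane at rt should oxidise ring B to the diquinone 2-[(1S)-1-(tert-butyldimethylsilyloxy)-4-methylpent-3-en-1-yl]naphthalene-1,4,5,8-tetrone F3, which is reduced in the work-up with aqueous Na2S2O4 to the naphthazarin 16. Any material that loses the silyl ether in this medium arrives at 17, the next compound of the route.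

3. Step 8. The oxidant may attack the ortho position instead of the para position C1, which is flanked by the branched side chain and the peri methoxy group, giving the ortho-quinone. Fallback (para-oxygenation by a small nucleophile by way of a quinone monoketal; sets out from 13 and returns at 14): PhI(OAc)2 (2.2 equiv) in MeOH at 0 °C should give, by way of 3-[(1S)-1-(tert-butyldimethylsilyloxy)-4-methylpent-3-en-1-yl]-4,5,8-trimethoxynaphthalen-1-ol F4, the monoketal 3-[(1S)-1-(tert-butyldimethylsilyloxy)-4-methylpent-3-en-1-yl]-4,4,5,8-tetramethoxynaphthalen-1(4H)-one F5, which aqueous acetic acid in THF should hydrolyse to 14.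

**Further compounds**

F1 | step 7 | pentacarbonyl[(2,5-dimethoxyphenyl)(methoxy)methylidene]chromium | COC(c1cc(OC)ccc1OC)=[Cr](=C=O)(=C=O)(=C=O)(=C=O)=C=O
F2 | step 7 | 2-[(1S)-1-(tert-butyldimethylsilyloxy)-4-methylpent-3-en-1-yl]-4,5,8-trimethoxynaphthalen-1-ol | CC(C)=CC[C@H](O[Si](C)(C)C(C)(C)C)c1cc(OC)c2c(OC)ccc(OC)c2c1O
F3 | step 9 | 2-[(1S)-1-(tert-butyldimethylsilyloxy)-4-methylpent-3-en-1-yl]naphthalene-1,4,5,8-tetrone | CC(C)=CC[C@H](O[Si](C)(C)C(C)(C)C)C1=CC(=O)C2=C(C1=O)C(=O)C=CC2=O
F4 | step 8 | 3-[(1S)-1-(tert-butyldimethylsilyloxy)-4-methylpent-3-en-1-yl]-4,5,8-trimethoxynaphthalen-1-ol | CC(C)=CC[C@H](O[Si](C)(C)C(C)(C)C)c1cc(O)c2c(OC)ccc(OC)c2c1OC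
F5 | step 8 | 3-[(1S)-1-(tert-butyldimethylsilyloxy)-4-methylpent-3-en-1-yl]-4,4,5,8-tetramethoxynaphthalen-1(4H)-one | CC(C)=CC[C@H](O[Si](C)(C)C(C)(C)C)C1=CC(=O)c2c(OC)ccc(OC)c2C1(OC)OC
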